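Assumption: the target has no stereocentre and is achiral, so "single enantiomer" means only the constitution drawn; no stereocontrol is needed.

## Retrosynthetic overview

1. The target comes from global hydrogenolysis of its hexadeca-O-benzyl ether.
2. The chain is grown from the ring A end. Each diaryl ether is made by Cu-catalysed O-arylation of a flanked phenol with a bromobenzaldehyde, and each CHO is then turned into the next phenol by Dakin oxidation. Rings C, E and F come from 2,6-bis(benzyloxy)-4-bromobenzaldehyde and ring D from 2,3,4-tris(benzyloxy)-6-bromobenzaldehyde.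
3. Ring A is the only ring that is built. The aryloxymalonyl chloride of ring B and dimethyl 3-oxopentanedioate are joined by an intermolecular Claisen-type C-acylation (the key C–C bond), followed by Dieckmann closure with aromatisation, decarboxylation and benzylation.
4. The ring B phenol comes from 2,3,4-trihydroxybenzaldehyde by benzylation, Dakin oxidation, ortho-formylation, allylation and a second Dakin oxidation.
5. Order: ring B (bought arene), ring A formed on its oxygen, then rings C, D, E and F attached in turn.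

## Route

Step 1
Reactants: 1 2,3,4-trihydroxybenzaldehyde
Product: 2 2,3,4-tris(benzyloxy)benzaldehyde
Conditions: BnBr (3.6 equiv), K2CO3, DMF, 70 °C
Reagents that add atoms: benzyl bromide, BrCc1ccccc1
Why: Williamson etherification of all three phenoxides, the chelated 2-OH included at 70 °C.

Step 2
Reactants: 2 2,3,4-tris(benzyloxy)benzaldehyde
Product: 4 2,3,4-tris(benzyloxy)phenol, via aryl formate 3 (not isolated)
Conditions: mCPBA, CH2Cl2, 0 °C to rt; then K2CO3 (cat.), MeOH, rt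
Reagents that add atoms: 3-chloroperoxybenzoic acid, OOC(=O)c1cccc(Cl)c1
Why: Dakin-type Baeyer–Villiger oxidation, in which the ortho/para-alkoxylated aryl group migrates to give the formate that is then methanolysed.

Step 3
Reactants: 4 2,3,4-tris(benzyloxy)phenol
Product: 5 3,4,5-tris(benzyloxy)-2-hydroxybenzaldehyde
Conditions: MgCl2, Et3N, (CH2O)n, MeCN, reflux
Reagents that add atoms: paraformaldehyde (formaldehyde), C=O
Why: Casnati–Skattebøl magnesium-phenoxide ortho-formylation, which can only occur at the single free ortho position.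

Step 4
Reactants: 5 3,4,5-tris(benzyloxy)-2-hydroxybenzaldehyde
Product: 6 2-(allyloxy)-3,4,5-tris(benzyloxy)benzaldehyde
Conditions: allyl bromide, K2CO3, DMF, 50 °C
Reagents that add atoms: allyl bromide, C=CCBr
Why: Williamson etherification installs an allyl group that is orthogonal to the benzyl ethers and stable to all later acid, base and acyl chloride conditions.

Step 5
Reactants: 6 2-(allyloxy)-3,4,5-tris(benzyloxy)benzaldehyde
Product: 8 2-(allyloxy)-3,4,5-tris(benzyloxy)phenol, via aryl formate 7 (not isolated)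
Conditions: mCPBA (1.1 equiv), NaHCO3, CH2Cl2, 0 °C; then K2CO3 (cat.), MeOH, rt
Reagents that add atoms: 3-chloroperoxybenzoic acid, OOC(=O)c1cccc(Cl)c1
Why: Dakin-type Baeyer–Villiger oxidation of the electron-rich aldehyde is much faster at 0 °C than epoxidation of the electron-poor allyl ether alkene.

Step 6
Reactants: 8 2-(allyloxy)-3,4,5-tris(benzyloxy)phenol; 9 dimethyl 2-chloromalonate
Product: 10 dimethyl 2-[2-(allyloxy)-3,4,5-tris(benzyloxy)phenoxy]malonate
Conditions: K2CO3, acetone, reflux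
Reagents that add atoms: none
Why: SN2 O-alkylation of the phenoxide by the chloromalonate, the standard entry to aryloxymalonates.

Step 7
Reactants: 10 dimethyl 2-[2-(allyloxy)-3,4,5-tris(benzyloxy)phenoxy]malonate
Product: 11 rac-2-[2-(allyloxy)-3,4,5-tris(benzyloxy)phenoxy]-3-methoxy-3-oxopropanoic acid
Conditions: KOH (1.05 equiv), THF/H2O, 0 °C; then dilute HCl to pH 2, 0 °C
Reagents that add atoms: potassium hydroxide, [K+].[OH-]
Why: selective monosaponification, because the first carboxylate deactivates the second ester; the new stereocentre is racemic, labile and erased in step 9.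

Step 8
Reactants: 11 rac-2-[2-(allyloxy)-3,4,5-tris(benzyloxy)phenoxy]-3-methoxy-3-oxopropanoic acid
Product: 12 rac-methyl 2-[2-(allyloxy)-3,4,5-tris(benzyloxy)phenoxy]-3-chloro-3-oxopropanoate
Conditions: (COCl)2, DMF (cat.), CH2Cl2, 0 °C to rt; concentrate, use crude
Reagents that add atoms: oxalyl chloride, ClC(=O)C(Cl)=O
Why: Vilsmeier-catalysed acid chloride formation under neutral conditions that leave the benzyl, allyl and methyl ester groups untouched.

Step 9
Reactants: 12 rac-methyl 2-[2-(allyloxy)-3,4,5-tris(benzyloxy)phenoxy]-3-chloro-3-oxopropanoate; 13 dimethyl 3-oxopentanedioate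
Product: 15 dimethyl 5-[2-(allyloxy)-3,4,5-tris(benzyloxy)phenoxy]-2,4,6-trihydroxybenzene-1,3-dicarboxylate, via acyclic triketo triester 14 (not isolated)
Conditions: 13 (1.5 equiv), MgCl2, pyridine, CH2Cl2, 0 °C to rt; then NaOMe, MeOH, 0 to 50 °C; aq. HCl
Reagents that add atoms: none
Why: crossed Claisen-type C-acylation of the magnesium enolate of 13 by the acid chloride (Rathke soft enolisation) forms the key C–C bond, and a Dieckmann condensation of the free CH2 onto the malonyl ester is pulled forward by aromatisation to the phloroglucinol, which removes all stereocentres.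

Step 10
Reactants: 15 dimethyl 5-[2-(allyloxy)-3,4,5-tris(benzyloxy)phenoxy]-2,4,6-trihydroxybenzene-1,3-dicarboxylate
Product: 17 2-[2-(allyloxy)-3,4,5-tris(benzyloxy)phenoxy]benzene-1,3,5-triyl triacetate, via triol 16 (not isolated)
Conditions: KOH, H2O/MeOH, reflux, argon; HCl to pH 2, 60 °C; extract, evaporate; then Ac2O, pyridine, rt
Reagents that add atoms: acetic anhydride, CC(=O)OC(C)=O
Why: saponification followed by the easy decarboxylation of 2,4,6-trihydroxybenzoic acids through their keto tautomers, with acetylation trapping the air-sensitive triol.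

Step 11
Reactants: 17 2-[2-(allyloxy)-3,4,5-tris(benzyloxy)phenoxy]benzene-1,3,5-triyl triacetate
Product: 18 2-(allyloxy)-3,4,5-tris(benzyloxy)-1-[2,4,6-tris(benzyloxy)phenoxy]benzene
Conditions: NaH, BnCl, DMF, H2O (3 equiv), 0 °C to rt
Reagents that add atoms: benzyl chloride, ClCc1ccccc1
Why: in situ deacetylation and Williamson benzylation keeps the free phenoxide concentration low, so O-benzylation wins over C-benzylation of the phloroglucinol ring.

Step 12
Reactants: 18 2-(allyloxy)-3,4,5-tris(benzyloxy)-1-[2,4,6-tris(benzyloxy)phenoxy]benzene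
Product: 19 2,3,4-tris(benzyloxy)-6-[2,4,6-tris(benzyloxy)phenoxy]phenol
Conditions: Pd(PPh3)4 (5 mol%), K2CO3, MeOH/THF, 60 °C
Reagents that add atoms: none
Why: Tsuji–Trost deallylation by zerovalent palladium transfers the allyl group to methoxide and leaves benzyl and diaryl ethers intact.

Step 13
Reactants: 20 4-bromo-2,6-difluorobenzaldehyde
Product: 21 2,6-bis(benzyloxy)-4-bromobenzaldehyde
Conditions: BnOH (2.2 equiv), K2CO3, DMF, 80 °C
Reagents that add atoms: benzyl alcohol, OCc1ccccc1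
Why: SNAr displaces the two fluorides ortho to the aldehyde, while the para bromide is a far poorer leaving group in addition–elimination and stays.

Step 14
Reactants: 19 2,3,4-tris(benzyloxy)-6-[2,4,6-tris(benzyloxy)phenoxy]phenol; 21 2,6-bis(benzyloxy)-4-bromobenzaldehyde
Product: 22 2,6-bis(benzyloxy)-4-{2,3,4-tris(benzyloxy)-6-[2,4,6-tris(benzyloxy)phenoxy]phenoxy}benzaldehyde
Conditions: CuI (20 mol%), picolinic acid (40 mol%), K3PO4, DMSO, 90 °C, argon
Reagents that add atoms: none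
Why: Ullmann-type O-arylation in which the aryl bromide is unhindered and activated by the para aldehyde, the combination that tolerates a doubly flanked phenol best.

Step 15
Reactants: 22 rings A–B–C aldehyde
Product: 24 2,6-bis(benzyloxy)-4-{2,3,4-tris(benzyloxy)-6-[2,4,6-tris(benzyloxy)phenoxy]phenoxy}phenol, via trimer formate 23 (not isolated)
Conditions: mCPBA (1.1 equiv), NaHCO3, CH2Cl2, 0 °C; then K2CO3 (cat.), MeOH/THF, rt
Reagents that add atoms: 3-chloroperoxybenzoic acid, OOC(=O)c1cccc(Cl)c1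
Why: Dakin-type Baeyer–Villiger oxidation of a 2,6-dialkoxy-4-aryloxybenzaldehyde, a substrate class in which aryl migration is fast and clean.

Step 16
Reactants: 25 5-bromo-1,2,3-trimethoxybenzene
Product: 26 5-bromobenzene-1,2,3-triol
Conditions: BBr3, CH2Cl2, −78 °C to rt; H2O
Reagents that add atoms: none
Why: Lewis acid demethylation of aryl methyl ethers, with the aryl bromide inert.

Step 17
Reactants: 26 5-bromobenzene-1,2,3-triol
Product: 27 1,2,3-tris(benzyloxy)-5-bromobenzene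
Conditions: BnBr, K2CO3, DMF, 60 °C, argon
Reagents that add atoms: benzyl bromide, BrCc1ccccc1
Why: Williamson etherification of a pyrogallol, which shows no competing C-alkylation.

Step 18
Reactants: 27 1,2,3-tris(benzyloxy)-5-bromobenzene
Product: 28 2,3,4-tris(benzyloxy)-6-bromobenzaldehyde
Conditions: POCl3, DMF, 80 °C; then aq. NaOAc
Reagents that add atoms: N,N-dimethylformamide, CN(C)C=O; water, O
Why: Vilsmeier–Haack formylation ortho/para to the alkoxy groups, where the two free positions are equivalent so only one isomer can form.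

Step 19
Reactants: 24 rings A–B–C phenol; 28 2,3,4-tris(benzyloxy)-6-bromobenzaldehyde
Product: 29 2,3,4-tris(benzyloxy)-6-[2,6-bis(benzyloxy)-4-{2,3,4-tris(benzyloxy)-6-[2,4,6-tris(benzyloxy)phenoxy]phenoxy}phenoxy]benzaldehyde
Conditions: CuI (20 mol%), picolinic acid (40 mol%), K3PO4, DMSO, 100 °C, argon
Reagents that add atoms: none
Why: Ullmann-type O-arylation accelerated by the ortho-formyl group of the bromide, which chelates monovalent copper and offsets the hindrance of the phenol.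

Step 20
Reactants: 29 rings A–D aldehyde
Product: 31 2,3,4-tris(benzyloxy)-6-[2,6-bis(benzyloxy)-4-{2,3,4-tris(benzyloxy)-6-[2,4,6-tris(benzyloxy)phenoxy]phenoxy}phenoxy]phenol, via tetramer formate 30 (not isolated)
Conditions: mCPBA (1.1 equiv), NaHCO3, CH2Cl2, 0 °C; then K2CO3 (cat.), MeOH/THF, rt
Reagents that add atoms: 3-chloroperoxybenzoic acid, OOC(=O)c1cccc(Cl)c1
Why: Dakin-type Baeyer–Villiger oxidation of an aldehyde that carries ortho aryloxy, ortho benzyloxy and para benzyloxy donors.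

Step 21
Reactants: 31 rings A–D phenol; 21 2,6-bis(benzyloxy)-4-bromobenzaldehyde
Product: 32 2,6-bis(benzyloxy)-4-(aryloxy)benzaldehyde in which the aryloxy group is the oxygen of phenol 31 (rings A–E aldehyde)
Conditions: CuI (20 mol%), picolinic acid (40 mol%), K3PO4, DMSO, 90 °C, argon
Reagents that add atoms: none
Why: the same Ullmann-type O-arylation as step 14, with the same electronic and steric situation at the reacting centres.

Step 22
Reactants: 32 rings A–E aldehyde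
Product: 34 2,6-bis(benzyloxy)-4-(aryloxy)phenol in which the aryloxy group is the oxygen of phenol 31 (rings A–E phenol), via pentamer formate 33 (not isolated)
Conditions: mCPBA (1.1 equiv), NaHCO3, CH2Cl2, 0 °C; then K2CO3 (cat.), MeOH/THF, rt
Reagents that add atoms: 3-chloroperoxybenzoic acid, OOC(=O)c1cccc(Cl)c1
Why: Dakin-type Baeyer–Villiger oxidation, identical in type to step 15.

Step 23
Reactants: 34 rings A–E phenol; 21 2,6-bis(benzyloxy)-4-bromobenzaldehyde
Product: 35 2,6-bis(benzyloxy)-4-(aryloxy)benzaldehyde in which the aryloxy group is the oxygen of phenol 34 (rings A–F aldehyde)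
Conditions: CuI (20 mol%), picolinic acid (40 mol%), K3PO4, DMSO, 90 °C, argon
Reagents that add atoms: none
Why: Ullmann-type O-arylation of a 2,6-dialkoxyphenol by an unhindered, aldehyde-activated bromide, as in steps 14 and 21.

Step 24
Reactants: 35 rings A–F aldehyde
Product: 37 2,6-bis(benzyloxy)-4-(aryloxy)phenol in which the aryloxy group is the oxygen of phenol 34 (rings A–F phenol), via hexamer formate 36 (not isolated)
Conditions: mCPBA (1.1 equiv), NaHCO3, CH2Cl2, 0 °C; then K2CO3 (cat.), MeOH/THF, rt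
Reagents that add atoms: 3-chloroperoxybenzoic acid, OOC(=O)c1cccc(Cl)c1
Why: Dakin-type Baeyer–Villiger oxidation turns the last formyl group into the 4-hydroxyl of ring F.

Step 25
Reactants: 37 rings A–F phenol
Product: 38 hexadeca-O-benzyl ether of the target
Conditions: BnBr, K2CO3, DMF, 50 °C, argon
Reagents that add atoms: benzyl bromide, BrCc1ccccc1
Why: Williamson etherification caps the oxidation-prone 2,6-dialkoxyphenol so that the fully protected hexamer can be purified and stored.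

Step 26
Reactants: 38 hexadeca-O-benzyl ether of the target
Product: 39 target CNP0218077.0
Conditions: H2 (1 atm), Pd(OH)2/C, THF/MeOH, rt; filter and concentrate under argon
Reagents that add atoms: none
Why: hydrogenolysis cleaves all sixteen benzyl ethers while diaryl ethers are inert, and the achiral product needs no stereocontrol.

## Compound list

1 | 2,3,4-trihydroxybenzaldehyde | O=Cc1ccc(O)c(O)c1O | starting material
2 | 2,3,4-tris(benzyloxy)benzaldehyde | O=Cc1ccc(OCc2ccccc2)c(OCc2ccccc2)c1OCc1ccccc1 | intermediate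
3 | 2,3,4-tris(benzyloxy)phenyl formate | O=COc1ccc(OCc2ccccc2)c(OCc2ccccc2)c1OCc1ccccc1 | intermediate (not isolated)
4 | 2,3,4-tris(benzyloxy)phenol | Oc1ccc(OCc2ccccc2)c(OCc2ccccc2)c1OCc1ccccc1 | intermediate
5 | 3,4,5-tris(benzyloxy)-2-hydroxybenzaldehyde | O=Cc1cc(OCc2ccccc2)c(OCc2ccccc2)c(OCc2ccccc2)c1O | intermediate
6 | 2-(allyloxy)-3,4,5-tris(benzyloxy)benzaldehyde | O=Cc1cc(OCc2ccccc2)c(OCc2ccccc2)c(OCc2ccccc2)c1OCC=C | intermediate
7 | 2-(allyloxy)-3,4,5-tris(benzyloxy)phenyl formate | O=COc1cc(OCc2ccccc2)c(OCc2ccccc2)c(OCc2ccccc2)c1OCC=C | intermediate (not isolated)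
8 | 2-(allyloxy)-3,4,5-tris(benzyloxy)phenol | Oc1cc(OCc2ccccc2)c(OCc2ccccc2)c(OCc2ccccc2)c1OCC=C | intermediate
9 | dimethyl 2-chloromalonate | COC(=O)C(Cl)C(=O)OC | starting material
10 | dimethyl 2-[2-(allyloxy)-3,4,5-tris(benzyloxy)phenoxy]malonate | COC(=O)C(Oc1cc(OCc2ccccc2)c(OCc2ccccc2)c(OCc2ccccc2)c1OCC=C)C(=O)OC | intermediate
11 | rac-2-[2-(allyloxy)-3,4,5-tris(benzyloxy)phenoxy]-3-methoxy-3-oxopropanoic acid | COC(=O)C(Oc1cc(OCc2ccccc2)c(OCc2ccccc2)c(OCc2ccccc2)c1OCC=C)C(=O)O | intermediate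
12 | rac-methyl 2-[2-(allyloxy)-3,4,5-tris(benzyloxy)phenoxy]-3-chloro-3-oxopropanoate | COC(=O)C(Oc1cc(OCc2ccccc2)c(OCc2ccccc2)c(OCc2ccccc2)c1OCC=C)C(=O)Cl | intermediate
13 | dimethyl 3-oxopentanedioate (dimethyl 1,3-acetonedicarboxylate) | COC(=O)CC(=O)CC(=O)OC | starting material
14 | dimethyl 2-[2-(allyloxy)-3,4,5-tris(benzyloxy)phenoxy]-4-(methoxycarbonyl)-3,5-dioxoheptanedioate (stereoisomer and enol mixture) | COC(=O)CC(=O)C(C(=O)OC)C(=O)C(Oc1cc(OCc2ccccc2)c(OCc2ccccc2)c(OCc2ccccc2)c1OCC=C)C(=O)OC | intermediate (not isolated)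
15 | dimethyl 5-[2-(allyloxy)-3,4,5-tris(benzyloxy)phenoxy]-2,4,6-trihydroxybenzene-1,3-dicarboxylate | COC(=O)c1c(O)c(C(=O)OC)c(O)c(Oc2cc(OCc3ccccc3)c(OCc3ccccc3)c(OCc3ccccc3)c2OCC=C)c1O | intermediate
16 | 2-[2-(allyloxy)-3,4,5-tris(benzyloxy)phenoxy]benzene-1,3,5-triol | Oc1cc(O)c(Oc2cc(OCc3ccccc3)c(OCc3ccccc3)c(OCc3ccccc3)c2OCC=C)c(O)c1 | intermediate (not isolated)
17 | 2-[2-(allyloxy)-3,4,5-tris(benzyloxy)phenoxy]benzene-1,3,5-triyl triacetate | CC(=O)Oc1cc(OC(C)=O)c(Oc2cc(OCc3ccccc3)c(OCc3ccccc3)c(OCc3ccccc3)c2OCC=C)c(OC(C)=O)c1 | intermediate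
18 | 2-(allyloxy)-3,4,5-tris(benzyloxy)-1-[2,4,6-tris(benzyloxy)phenoxy]benzene (rings A–B allyl ether) | C=CCOc1c(Oc2c(OCc9ccccc9)cc(OCc9ccccc9)cc2OCc9ccccc9)cc(OCc9ccccc9)c(OCc9ccccc9)c1OCc9ccccc9 | intermediate
19 | 2,3,4-tris(benzyloxy)-6-[2,4,6-tris(benzyloxy)phenoxy]phenol (rings A–B phenol) | Oc1c(Oc2c(OCc9ccccc9)cc(OCc9ccccc9)cc2OCc9ccccc9)cc(OCc9ccccc9)c(OCc9ccccc9)c1OCc9ccccc9 | intermediate
20 | 4-bromo-2,6-difluorobenzaldehyde | O=Cc1c(F)cc(Br)cc1F | starting material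
21 | 2,6-bis(benzyloxy)-4-bromobenzaldehyde | O=Cc1c(OCc2ccccc2)cc(Br)cc1OCc1ccccc1 | intermediate
22 | 2,6-bis(benzyloxy)-4-{2,3,4-tris(benzyloxy)-6-[2,4,6-tris(benzyloxy)phenoxy]phenoxy}benzaldehyde (rings A–B–C aldehyde) | O=Cc1c(OCc9ccccc9)cc(Oc3c(Oc2c(OCc9ccccc9)cc(OCc9ccccc9)cc2OCc9ccccc9)cc(OCc9ccccc9)c(OCc9ccccc9)c3OCc9ccccc9)cc1OCc9ccccc9 | intermediate
23 | formate ester of phenol 24 (rings A–B–C formate) | O=COc1c(OCc9ccccc9)cc(Oc3c(Oc2c(OCc9ccccc9)cc(OCc9ccccc9)cc2OCc9ccccc9)cc(OCc9ccccc9)c(OCc9ccccc9)c3OCc9ccccc9)cc1OCc9ccccc9 | intermediate (not isolated)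
24 | 2,6-bis(benzyloxy)-4-{2,3,4-tris(benzyloxy)-6-[2,4,6-tris(benzyloxy)phenoxy]phenoxy}phenol (rings A–B–C phenol) | Oc1c(OCc9ccccc9)cc(Oc3c(Oc2c(OCc9ccccc9)cc(OCc9ccccc9)cc2OCc9ccccc9)cc(OCc9ccccc9)c(OCc9ccccc9)c3OCc9ccccc9)cc1OCc9ccccc9 | intermediate
25 | 5-bromo-1,2,3-trimethoxybenzene | COc1cc(Br)cc(OC)c1OC | starting material
26 | 5-bromobenzene-1,2,3-triol | Oc1cc(Br)cc(O)c1O | intermediate
27 | 1,2,3-tris(benzyloxy)-5-bromobenzene | Brc1cc(OCc2ccccc2)c(OCc2ccccc2)c(OCc2ccccc2)c1 | intermediate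
28 | 2,3,4-tris(benzyloxy)-6-bromobenzaldehyde | O=Cc1c(Br)cc(OCc2ccccc2)c(OCc2ccccc2)c1OCc1ccccc1 | intermediate
29 | 2,3,4-tris(benzyloxy)-6-(aryloxy)benzaldehyde, aryloxy = oxygen of phenol 24 (rings A–D aldehyde) | O=Cc1c(Oc4c(OCc9ccccc9)cc(Oc3c(Oc2c(OCc9ccccc9)cc(OCc9ccccc9)cc2OCc9ccccc9)cc(OCc9ccccc9)c(OCc9ccccc9)c3OCc9ccccc9)cc4OCc9ccccc9)cc(OCc9ccccc9)c(OCc9ccccc9)c1OCc9ccccc9 | intermediate
30 | formate ester of phenol 31 (rings A–D formate) | O=COc1c(Oc4c(OCc9ccccc9)cc(Oc3c(Oc2c(OCc9ccccc9)cc(OCc9ccccc9)cc2OCc9ccccc9)cc(OCc9ccccc9)c(OCc9ccccc9)c3OCc9ccccc9)cc4OCc9ccccc9)cc(OCc9ccccc9)c(OCc9ccccc9)c1OCc9ccccc9 | intermediate (not isolated)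
31 | 2,3,4-tris(benzyloxy)-6-(aryloxy)phenol, aryloxy = oxygen of phenol 24 (rings A–D phenol) | Oc1c(Oc4c(OCc9ccccc9)cc(Oc3c(Oc2c(OCc9ccccc9)cc(OCc9ccccc9)cc2OCc9ccccc9)cc(OCc9ccccc9)c(OCc9ccccc9)c3OCc9ccccc9)cc4OCc9ccccc9)cc(OCc9ccccc9)c(OCc9ccccc9)c1OCc9ccccc9 | intermediate
32 | 2,6-bis(benzyloxy)-4-(aryloxy)benzaldehyde, aryloxy = oxygen of phenol 31 (rings A–E aldehyde) | O=Cc1c(OCc9ccccc9)cc(Oc5c(Oc4c(OCc9ccccc9)cc(Oc3c(Oc2c(OCc9ccccc9)cc(OCc9ccccc9)cc2OCc9ccccc9)cc(OCc9ccccc9)c(OCc9ccccc9)c3OCc9ccccc9)cc4OCc9ccccc9)cc(OCc9ccccc9)c(OCc9ccccc9)c5OCc9ccccc9)cc1OCc9ccccc9 | intermediate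
33 | formate ester of phenol 34 (rings A–E formate) | O=COc1c(OCc9ccccc9)cc(Oc5c(Oc4c(OCc9ccccc9)cc(Oc3c(Oc2c(OCc9ccccc9)cc(OCc9ccccc9)cc2OCc9ccccc9)cc(OCc9ccccc9)c(OCc9ccccc9)c3OCc9ccccc9)cc4OCc9ccccc9)cc(OCc9ccccc9)c(OCc9ccccc9)c5OCc9ccccc9)cc1OCc9ccccc9 | intermediate (not isolated)
34 | 2,6-bis(benzyloxy)-4-(aryloxy)phenol, aryloxy = oxygen of phenol 31 (rings A–E phenol) | Oc1c(OCc9ccccc9)cc(Oc5c(Oc4c(OCc9ccccc9)cc(Oc3c(Oc2c(OCc9ccccc9)cc(OCc9ccccc9)cc2OCc9ccccc9)cc(OCc9ccccc9)c(OCc9ccccc9)c3OCc9ccccc9)cc4OCc9ccccc9)cc(OCc9ccccc9)c(OCc9ccccc9)c5OCc9ccccc9)cc1OCc9ccccc9 | intermediate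
35 | 2,6-bis(benzyloxy)-4-(aryloxy)benzaldehyde, aryloxy = oxygen of phenol 34 (rings A–F aldehyde) | O=Cc1c(OCc9ccccc9)cc(Oc6c(OCc9ccccc9)cc(Oc5c(Oc4c(OCc9ccccc9)cc(Oc3c(Oc2c(OCc9ccccc9)cc(OCc9ccccc9)cc2OCc9ccccc9)cc(OCc9ccccc9)c(OCc9ccccc9)c3OCc9ccccc9)cc4OCc9ccccc9)cc(OCc9ccccc9)c(OCc9ccccc9)c5OCc9ccccc9)cc6OCc9ccccc9)cc1OCc9ccccc9 | intermediate
36 | formate ester of phenol 37 (rings A–F formate) | O=COc1c(OCc9ccccc9)cc(Oc6c(OCc9ccccc9)cc(Oc5c(Oc4c(OCc9ccccc9)cc(Oc3c(Oc2c(OCc9ccccc9)cc(OCc9ccccc9)cc2OCc9ccccc9)cc(OCc9ccccc9)c(OCc9ccccc9)c3OCc9ccccc9)cc4OCc9ccccc9)cc(OCc9ccccc9)c(OCc9ccccc9)c5OCc9ccccc9)cc6OCc9ccccc9)cc1OCc9ccccc9 | intermediate (not isolated)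
37 | 2,6-bis(benzyloxy)-4-(aryloxy)phenol, aryloxy = oxygen of phenol 34 (rings A–F phenol) | Oc1c(OCc9ccccc9)cc(Oc6c(OCc9ccccc9)cc(Oc5c(Oc4c(OCc9ccccc9)cc(Oc3c(Oc2c(OCc9ccccc9)cc(OCc9ccccc9)cc2OCc9ccccc9)cc(OCc9ccccc9)c(OCc9ccccc9)c3OCc9ccccc9)cc4OCc9ccccc9)cc(OCc9ccccc9)c(OCc9ccccc9)c5OCc9ccccc9)cc6OCc9ccccc9)cc1OCc9ccccc9 | intermediate
38 | hexadeca-O-benzyl ether of the target (benzyl ether of 37) | c9ccccc9COc1c(OCc9ccccc9)cc(Oc6c(OCc9ccccc9)cc(Oc5c(Oc4c(OCc9ccccc9)cc(Oc3c(Oc2c(OCc9ccccc9)cc(OCc9ccccc9)cc2OCc9ccccc9)cc(OCc9ccccc9)c(OCc9ccccc9)c3OCc9ccccc9)cc4OCc9ccccc9)cc(OCc9ccccc9)c(OCc9ccccc9)c5OCc9ccccc9)cc6OCc9ccccc9)cc1OCc9ccccc9 | intermediate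
39 | CNP0218077.0, hexameric fuhalol (achiral) | Oc1cc(O)c(Oc2cc(O)c(O)c(O)c2Oc2cc(O)c(Oc3cc(O)c(O)c(O)c3Oc3cc(O)c(Oc4cc(O)c(O)c(O)c4)c(O)c3)c(O)c2)c(O)c1 | target

## Summary

Total step count: 26.
Longest linear sequence: 22 steps (steps 1–12, 14, 15 and 19–26).

The three steps most likely to fail, each with one fallback:

Step 9 (acylation and Dieckmann ring closure to 15). The acyclic intermediate 14 can lactonise to a pyranone or suffer retro-Claisen cleavage instead of closing to the benzene ring. The fallback gives up building ring A and attaches it as a preformed arene. Commercial 1,3,5-tris(benzyloxy)benzene is formylated (POCl3, DMF) to 2,4,6-tris(benzyloxy)benzaldehyde F1. Dakin oxidation (mCPBA; then K2CO3, MeOH) passes through 2,4,6-tris(benzyloxy)phenyl formate F2 and gives 2,4,6-tris(benzyloxy)phenol F3. This phenol is O-arylated with bromoaldehyde 28 (CuI, picolinic acid, K3PO4, DMSO) to 2,3,4-tris(benzyloxy)-6-[2,4,6-tris(benzyloxy)phenoxy]benzaldehyde F4. A second Dakin oxidation through 2,3,4-tris(benzyloxy)-6-[2,4,6-tris(benzyloxy)phenoxy]phenyl formate F5 gives phenol 19. The fallback sets out from 28 and comes back to the route at 19.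

Step 19 (Cu-catalysed union of the flanked trimer phenol 24 with 28, a triply ortho-substituted diaryl ether). If copper catalysis fails on steric grounds, the bond is made by uncatalysed SNAr with a fluoride leaving group. Bromide 27 is lithiated (n-BuLi, THF, −78 °C) and quenched with N-fluorobenzenesulfonimide to give 1,2,3-tris(benzyloxy)-5-fluorobenzene F6. Vilsmeier–Haack formylation (POCl3, DMF) gives 2,3,4-tris(benzyloxy)-6-fluorobenzaldehyde F7. The phenoxide of 24 displaces the fluoride ortho to the aldehyde (Cs2CO3, DMSO, 110 °C) to give 29. The fallback sets out from 27 (with 24 as partner) and comes back to the route at 29.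

Step 14 (Cu-catalysed arylation of phenol 19, flanked by a bulky aryloxy and a benzyloxy group; steps 21 and 23 are of the same kind). If the Ullmann coupling stalls, the polarity of the aryl partner is changed to a boron reagent and the ether is made oxidatively. Bromide 21 undergoes Miyaura borylation (Pd(dppf)Cl2, bis(pinacolato)diboron, KOAc, dioxane, 90 °C) to 2,6-bis(benzyloxy)-4-(4,4,5,5-tetramethyl-1,3,2-dioxaborolan-2-yl)benzaldehyde F8. F8 is coupled with phenol 19 under Chan–Evans–Lam conditions (Cu(OAc)2, pyridine, B(OH)3, 4 Å molecular sieves, MeCN, 60 °C, air), which are known to accept doubly ortho-substituted phenols with unhindered aryl boron partners, to give 22. The fallback sets out from 21 (with 19 as partner) and comes back to the route at 22; the same boronate serves for steps 21 and 23.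

## Further compounds

F1 | step 9 | 2,4,6-tris(benzyloxy)benzaldehyde | O=Cc1c(OCc2ccccc2)cc(OCc2ccccc2)cc1OCc1ccccc1
F2 | step 9 | 2,4,6-tris(benzyloxy)phenyl formate | O=COc1c(OCc2ccccc2)cc(OCc2ccccc2)cc1OCc1ccccc1
F3 | step 9 | 2,4,6-tris(benzyloxy)phenol | Oc1c(OCc2ccccc2)cc(OCc2ccccc2)cc1OCc1ccccc1
F4 | step 9 | 2,3,4-tris(benzyloxy)-6-[2,4,6-tris(benzyloxy)phenoxy]benzaldehyde | O=Cc1c(Oc2c(OCc9ccccc9)cc(OCc9ccccc9)cc2OCc9ccccc9)cc(OCc9ccccc9)c(OCc9ccccc9)c1OCc9ccccc9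
F5 | step 9 | 2,3,4-tris(benzyloxy)-6-[2,4,6-tris(benzyloxy)phenoxy]phenyl formate | O=COc1c(Oc2c(OCc9ccccc9)cc(OCc9ccccc9)cc2OCc9ccccc9)cc(OCc9ccccc9)c(OCc9ccccc9)c1OCc9ccccc9
F6 | step 19 | 1,2,3-tris(benzyloxy)-5-fluorobenzene | Fc1cc(OCc2ccccc2)c(OCc2ccccc2)c(OCc2ccccc2)c1
F7 | step 19 | 2,3,4-tris(benzyloxy)-6-fluorobenzaldehyde | O=Cc1c(F)cc(OCc2ccccc2)c(OCc2ccccc2)c1OCc1ccccc1
F8 | step 14 | 2,6-bis(benzyloxy)-4-(4,4,5,5-tetramethyl-1,3,2-dioxaborolan-2-yl)benzaldehyde | O=Cc1c(OCc2ccccc2)cc(B2OC(C)(C)C(C)(C)O2)cc1OCc1ccccc1
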